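**Plan**

- Retrosynthesis: the C2–C3 bond of ring C is cut first (carbene C–H insertion). The diazo ketone is traced to a deoxybenzoin, the C4–C4a bond to a ring-A aryllithium plus a ring-B arylacetic Weinreb amide, the acyl carbon to a one-carbon homologation of a benzaldehyde, and the C5'–C(CH3)2 bond to a Claisen rearrangement.
- Enabling feature: C2 of ring C is a methylene bound to O1 of ring A and lies 1,6 to C3, so in the precursor it is the methyl of a ring-A methoxy group ortho to the C4 ketone.
- Forward: ring B is built first (O-4 prenylation, 2,3-diphenylmethylene ketal, Claisen shift, O-methylation), extended to the arylacetic amide, acylated by ring A and diazotised. Ring C is closed last, followed by two deprotections.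
- Stereochemistry: C3 (S), the only stereocentre, is created in the ring-closing insertion under control of Rh2(PTTL)4; everything after it is kept non-basic.

Key step: step 12

Assumption: the route is written for whichever Rh2(PTTL)4 antipode delivers the 3S product.

Abbreviation: ArB = 7-methoxy-6-(2-methylbut-3-en-2-yl)-2,2-diphenyl-1,3-benzodioxol-4-yl, i.e. ring B carrying the diphenylmethylene ketal on O-2'/O-3', the 4'-methyl ether and the 5'-(1,1-dimethylallyl) group.

**Route**

Step 1
Reactants: 1 2,3,4-trihydroxybenzaldehyde; 2 prenyl bromide (1-bromo-3-methylbut-2-ene)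
Product: 3 2,3-dihydroxy-4-[(3-methylbut-2-en-1-yl)oxy]benzaldehyde
Conditions: NaHCO3, DMF, 40 °C
Reagents that add atoms: none
Why: Williamson etherification under bicarbonate should go to O-4, because only the 4-OH (para to the formyl group and not held in the hydrogen bond that ties up the 2-OH) is acidic enough to be ionised.

Step 2
Reactants: 3 2,3-dihydroxy-4-[(3-methylbut-2-en-1-yl)oxy]benzaldehyde; 4 dichlorodiphenylmethane
Product: 5 7-[(3-methylbut-2-en-1-yl)oxy]-2,2-diphenyl-1,3-benzodioxole-4-carbaldehyde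
Conditions: K2CO3, MeCN, 60 °C
Reagents that add atoms: none
Why: Ketalisation by double O-alkylation of the only remaining 1,2-diol with the benzhydrylic dichloride, run under basic conditions so that no HCl can cleave the allylic ether.

Step 3
Reactants: 5 7-[(3-methylbut-2-en-1-yl)oxy]-2,2-diphenyl-1,3-benzodioxole-4-carbaldehyde
Product: 6 7-hydroxy-6-(2-methylbut-3-en-2-yl)-2,2-diphenyl-1,3-benzodioxole-4-carbaldehyde
Conditions: PhNEt2, 190 °C, sealed tube
Reagents that add atoms: none
Why: Aromatic Claisen rearrangement, in which the [3,3] shift can end productively only at the single ortho position that carries hydrogen, where the allyl unit arrives inverted as the 1,1-dimethylallyl group and the dienone tautomerises to the phenol.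

Step 4
Reactants: 6 7-hydroxy-6-(2-methylbut-3-en-2-yl)-2,2-diphenyl-1,3-benzodioxole-4-carbaldehyde
Product: 7 7-methoxy-6-(2-methylbut-3-en-2-yl)-2,2-diphenyl-1,3-benzodioxole-4-carbaldehyde (ArB–CHO)
Conditions: MeI, K2CO3, DMF, rt
Reagents that add atoms: iodomethane, CI
Why: Williamson methylation of the only free phenol, which is flanked on both sides but should still accept the small electrophile.

Step 5
Reactants: 7 ArB–CHO
Product: 8 ArB–CH=CH–OMe, 7-methoxy-4-(2-methoxyethenyl)-6-(2-methylbut-3-en-2-yl)-2,2-diphenyl-1,3-benzodioxole (E/Z mixture)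
Conditions: Ph3P(CH2OMe)Cl, KOtBu, THF, 0 °C to rt
Reagents that add atoms: (methoxymethyl)triphenylphosphonium chloride, COC[P+](c1ccccc1)(c1ccccc1)c1ccccc1.[Cl-]
Why: Wittig olefination with the non-stabilised methoxymethylene ylide adds the one carbon needed; the alkene geometry is irrelevant because both isomers hydrolyse to the same aldehyde.

Step 6
Reactants: 8 ArB–CH=CH–OMe (E/Z mixture)
Product: 9 ArB–CH2–CHO, 2-ArB-acetaldehyde
Conditions: 2 M aq HCl, THF, 40 °C
Reagents that add atoms: water, O
Why: Acid-catalysed enol ether hydrolysis (C-protonation, oxocarbenium ion, hemiacetal collapse) should free the arylacetaldehyde, while the catechol ketal, whose aryl-bound oxygens are poorly basic, is expected to hold in dilute acid at this temperature.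

Step 7
Reactants: 9 ArB–CH2–CHO
Product: 10 ArB–CH2–CO2H, 2-ArB-acetic acid
Conditions: NaClO2, NaH2PO4, 2-methyl-2-butene, t-BuOH/H2O, 0 °C to rt
Reagents that add atoms: sodium chlorite, [Na+].[O-]Cl=O
Why: Pinnick oxidation of the aldehyde, with excess 2-methyl-2-butene taking up the hypochlorous acid before it can reach the hindered vinyl group or the electron-rich arene.

Step 8
Reactants: 10 ArB–CH2–CO2H
Product: 12 ArB–CH2–C(=O)N(OMe)Me, N-methoxy-N-methyl-2-ArB-acetamide, via acyl imidazole 11 (not isolated)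
Conditions: CDI, CH2Cl2, rt; then MeNHOMe·HCl, rt
Reagents that add atoms: N,O-dimethylhydroxylamine hydrochloride, CNOC.Cl
Why: Activation of the acid as its acyl imidazole and aminolysis give the Weinreb amide under neutral conditions that spare the ketal.

Step 9
Reactants: 13 4-bromo-3-methoxyphenol
Product: 14 (4-bromo-3-methoxyphenoxy)(tert-butyl)dimethylsilane
Conditions: TBSCl, imidazole, DMF, rt
Reagents that add atoms: tert-butyldimethylsilyl chloride, CC(C)(C)[Si](C)(C)Cl
Why: Standard silylation of a phenol gives a protecting group that carries no C–H bond on an oxygen-bound carbon and is later removed by fluoride.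

Step 10
Reactants: 12 N-methoxy-N-methyl-2-ArB-acetamide; 14 (4-bromo-3-methoxyphenoxy)(tert-butyl)dimethylsilane
Product: 16 1-[4-(tert-butyldimethylsilyloxy)-2-methoxyphenyl]-2-ArB-ethan-1-one (deoxybenzoin), via aryllithium 15 (not isolated)
Conditions: 14, n-BuLi, THF, −78 °C; then 12, −78 to −20 °C; aq NH4Cl
Reagents that add atoms: none
Why: Bromine–lithium exchange followed by Weinreb ketone synthesis, in which the aryllithium adds at low temperature to a chelated tetrahedral adduct that cannot over-add, and the silyloxy group para to lithium cannot migrate.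

Step 11
Reactants: 16 1-[4-(tert-butyldimethylsilyloxy)-2-methoxyphenyl]-2-ArB-ethan-1-one
Product: 17 2-diazo-1-[4-(tert-butyldimethylsilyloxy)-2-methoxyphenyl]-2-ArB-ethan-1-one
Conditions: p-ABSA, DBU, MeCN, 0 °C to rt
Reagents that add atoms: 4-acetamidobenzenesulfonyl azide (p-ABSA), CC(=O)Nc1ccc(cc1)S(=O)(=O)N=[N+]=[N-]
Why: Regitz diazo transfer to the methylene that is both benzylic and alpha to the ketone, which an amidine base ionises without harming the silyl ether or the ketal.

Step 12
Reactants: 17 2-diazo-1-[4-(tert-butyldimethylsilyloxy)-2-methoxyphenyl]-2-ArB-ethan-1-one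
Product: 18 (3S)-7-(tert-butyldimethylsilyloxy)-3-ArB-chroman-4-one
Conditions: dirhodium tetrakis[N-phthaloyl-tert-leucinate], Rh2(PTTL)4 (1 mol %, enantiomer chosen for the 3S configuration of 18), CH2Cl2, 4 Å MS, 17 added by syringe pump to 0.005 M, 0 °C to rt
Reagents that add atoms: none
Why: Rh2(PTTL)4 should expel dinitrogen from 17 to give an aryl-substituted keto carbene on divalent rhodium at the future C3, whose vacant orbital engages a C–H bond of the neighbouring ring-A methoxy group in a concerted three-centre insertion that forms C2–C3 and delivers the hydrogen to C3. The closest known reaction type is the chiral dirhodium carboxylate-catalysed cyclisation of alpha-diazo ketones of 2-alkoxyaryl ketones to chroman-4-ones, together with the insertion of aryl-substituted acceptor carbenes into C–H bonds of methyl ethers. Ring C closes by 1,6 C–H insertion through a six-membered cyclic transition state made of C3, C4, C4a, C8a, O1 and C2. The one new stereocentre, C3, arises at the carbene carbon itself and is controlled by the chiral N-phthaloyl-tert-leucinate ligand sphere, which exposes one face of the rhodium-bound carbene to the incoming C–H bond. The step needs chemoselectivity for insertion over Stevens-type chemistry of the five-membered oxonium ylide at the methoxy oxygen and site selectivity against other C–H bonds: a methyl group migrates poorly so ylide formation should be reversible, the diphenylmethylene ketal leaves no C–H on a carbon attached to O-2' (which would open the favoured five-membered insertion on ring B), and the silyl ether and the vinyl group are out of intramolecular reach. High dilution and slow addition keep carbene dimerisation and intermolecular cyclopropanation of the hindered terminal alkene in check.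

Step 13
Reactants: 18 (3S)-7-(tert-butyldimethylsilyloxy)-3-ArB-chroman-4-one
Product: 19 (3S)-7-hydroxy-3-ArB-chroman-4-one
Conditions: TBAF, AcOH (1:1), THF, 0 °C
Reagents that add atoms: none
Why: Fluoride cleaves the aryl Si–O bond, and the acetic acid buffer keeps the medium from becoming basic enough to enolise C3 or open ring C by retro-oxa-Michael reaction.

Step 14
Reactants: 19 (3S)-7-hydroxy-3-ArB-chroman-4-one
Product: 20 (3S)-3-[2,3-dihydroxy-4-methoxy-5-(2-methylbut-3-en-2-yl)phenyl]-7-hydroxychroman-4-one (target)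
Conditions: AcOH/H2O 4:1, 80 °C
Reagents that add atoms: none
Why: Acid hydrolysis of the diphenylmethylene ketal through the diaryl-stabilised oxocarbenium ion releases the catechol and benzophenone under non-basic conditions that should leave the methyl ether, the terminal alkene (not adjacent to a free phenol) and, provided enolisation stays slow, the C3 stereocentre untouched.

**Compound list**

1 | 2,3,4-trihydroxybenzaldehyde | O=Cc1ccc(O)c(O)c1O | starting material
2 | prenyl bromide (1-bromo-3-methylbut-2-ene) | CC(C)=CCBr | starting material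
3 | 2,3-dihydroxy-4-[(3-methylbut-2-en-1-yl)oxy]benzaldehyde | O=Cc1ccc(OCC=C(C)C)c(O)c1O | intermediate
4 | dichlorodiphenylmethane | ClC(Cl)(c1ccccc1)c1ccccc1 | starting material
5 | 7-[(3-methylbut-2-en-1-yl)oxy]-2,2-diphenyl-1,3-benzodioxole-4-carbaldehyde | O=Cc1ccc(OCC=C(C)C)c2OC(c3ccccc3)(c3ccccc3)Oc12 | intermediate
6 | 7-hydroxy-6-(2-methylbut-3-en-2-yl)-2,2-diphenyl-1,3-benzodioxole-4-carbaldehyde | O=Cc1cc(C(C)(C)C=C)c(O)c2OC(c3ccccc3)(c3ccccc3)Oc12 | intermediate
7 | 7-methoxy-6-(2-methylbut-3-en-2-yl)-2,2-diphenyl-1,3-benzodioxole-4-carbaldehyde | O=Cc1cc(C(C)(C)C=C)c(OC)c2OC(c3ccccc3)(c3ccccc3)Oc12 | intermediate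
8 | 7-methoxy-4-(2-methoxyethenyl)-6-(2-methylbut-3-en-2-yl)-2,2-diphenyl-1,3-benzodioxole (E/Z mixture) | COC=Cc1cc(C(C)(C)C=C)c(OC)c2OC(c3ccccc3)(c3ccccc3)Oc12 | intermediate
9 | 2-[7-methoxy-6-(2-methylbut-3-en-2-yl)-2,2-diphenyl-1,3-benzodioxol-4-yl]acetaldehyde | O=CCc1cc(C(C)(C)C=C)c(OC)c2OC(c3ccccc3)(c3ccccc3)Oc12 | intermediate
10 | 2-[7-methoxy-6-(2-methylbut-3-en-2-yl)-2,2-diphenyl-1,3-benzodioxol-4-yl]acetic acid | OC(=O)Cc1cc(C(C)(C)C=C)c(OC)c2OC(c3ccccc3)(c3ccccc3)Oc12 | intermediate
11 | 1-(1H-imidazol-1-yl)-2-[7-methoxy-6-(2-methylbut-3-en-2-yl)-2,2-diphenyl-1,3-benzodioxol-4-yl]ethan-1-one (acyl imidazole, not isolated) | O=C(Cc1cc(C(C)(C)C=C)c(OC)c2OC(c3ccccc3)(c3ccccc3)Oc12)n1ccnc1 | intermediate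
12 | N-methoxy-N-methyl-2-[7-methoxy-6-(2-methylbut-3-en-2-yl)-2,2-diphenyl-1,3-benzodioxol-4-yl]acetamide | CON(C)C(=O)Cc1cc(C(C)(C)C=C)c(OC)c2OC(c3ccccc3)(c3ccccc3)Oc12 | intermediate
13 | 4-bromo-3-methoxyphenol | COc1cc(O)ccc1Br | starting material
14 | (4-bromo-3-methoxyphenoxy)(tert-butyl)dimethylsilane | COc1cc(O[Si](C)(C)C(C)(C)C)ccc1Br | intermediate
15 | [4-(tert-butyldimethylsilyloxy)-2-methoxyphenyl]lithium (not isolated) | COc1cc(O[Si](C)(C)C(C)(C)C)ccc1[Li] | intermediate
16 | 1-[4-(tert-butyldimethylsilyloxy)-2-methoxyphenyl]-2-[7-methoxy-6-(2-methylbut-3-en-2-yl)-2,2-diphenyl-1,3-benzodioxol-4-yl]ethan-1-one | COc1cc(O[Si](C)(C)C(C)(C)C)ccc1C(=O)Cc1cc(C(C)(C)C=C)c(OC)c2OC(c3ccccc3)(c3ccccc3)Oc12 | intermediate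
17 | 2-diazo-1-[4-(tert-butyldimethylsilyloxy)-2-methoxyphenyl]-2-[7-methoxy-6-(2-methylbut-3-en-2-yl)-2,2-diphenyl-1,3-benzodioxol-4-yl]ethan-1-one | COc1cc(O[Si](C)(C)C(C)(C)C)ccc1C(=O)C(=[N+]=[N-])c1cc(C(C)(C)C=C)c(OC)c2OC(c3ccccc3)(c3ccccc3)Oc12 | intermediate
18 | (3S)-7-(tert-butyldimethylsilyloxy)-3-[7-methoxy-6-(2-methylbut-3-en-2-yl)-2,2-diphenyl-1,3-benzodioxol-4-yl]chroman-4-one | C=CC(C)(C)c1cc([C@H]2COc3cc(O[Si](C)(C)C(C)(C)C)ccc3C2=O)c2OC(c3ccccc3)(c3ccccc3)Oc2c1OC | intermediate
19 | (3S)-7-hydroxy-3-[7-methoxy-6-(2-methylbut-3-en-2-yl)-2,2-diphenyl-1,3-benzodioxol-4-yl]chroman-4-one | C=CC(C)(C)c1cc([C@H]2COc3cc(O)ccc3C2=O)c2OC(c3ccccc3)(c3ccccc3)Oc2c1OC | intermediate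
20 | (3S)-3-[2,3-dihydroxy-4-methoxy-5-(2-methylbut-3-en-2-yl)phenyl]-7-hydroxychroman-4-one | C=CC(C)(C)c1cc([C@H]2COc3cc(O)ccc3C2=O)c(O)c(O)c1OC | target

**Step count**

Total: 14 steps. Longest linear sequence: 13 steps (steps 1–8 and 10–14 from 1); step 9 is a one-step side branch.

**Steps most likely to fail**

1. Step 12. The risk is diversion of the rhodium carbene into the five-membered oxonium ylide at the methoxy oxygen (methyl shift or demethylation) faster than it inserts, or insertion with poor facial selectivity at the carbene carbon. The fallback sets out from 16 and comes back at 18 without any carbene. MgI2 etherate in toluene/Et2O would cleave only the ketone-chelated ring-A methyl ether to give 1-[4-(tert-butyldimethylsilyloxy)-2-hydroxyphenyl]-2-ArB-ethan-1-one F1. N,N-Dimethylformamide dimethyl acetal would then supply C2 and close ring C as the isoflavone 7-(tert-butyldimethylsilyloxy)-3-ArB-4H-chromen-4-one F2. Asymmetric transfer hydrogenation with RuCl(p-cymene)[(S,S)-TsDPEN] (or its mirror image, whichever sets 3S) and HCO2H/Et3N reduces isoflavones through the configurationally labile isoflavanone under dynamic kinetic resolution; it should give the cis alcohol (3S,4S)-7-(tert-butyldimethylsilyloxy)-3-ArB-chroman-4-ol F3. Dess–Martin periodinane would then restore the C4 ketone without touching C3 and give 18.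

2. Step 14. The risk is acid-promoted enolisation of the alpha-aryl ketone during the ketal hydrolysis, which would erode the C3 configuration. The fallback sets out from 16 and comes back at 20; it moves the acid step in front of the stereocentre. Aqueous acetic acid would hydrolyse the ketal of 16 to the catechol 1-[4-(tert-butyldimethylsilyloxy)-2-methoxyphenyl]-2-[2,3-dihydroxy-4-methoxy-5-(2-methylbut-3-en-2-yl)phenyl]ethan-1-one F4. TBSOTf/2,6-lutidine would silylate both hydroxyls to the tris-silyl deoxybenzoin F5, and diazo transfer (p-ABSA, DBU) would give the tris-silyl diazo ketone F6. The same Rh2(PTTL)4 insertion, with the catalyst enantiomer that sets 3S, would give the tris-silyl isoflavanone (3S)-7-(tert-butyldimethylsilyloxy)-3-[2,3-bis(tert-butyldimethylsilyloxy)-4-methoxy-5-(2-methylbut-3-en-2-yl)phenyl]chroman-4-one F7; silicon rather than carbon sits on O-2', so there is still no C–H on an oxygen-bound carbon within five-ring reach. One buffered fluoride treatment (TBAF/AcOH) would then give 20.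

3. Step 3. The risk is further rearrangement of the first-formed ortho-(1,1-dimethylallyl)phenol at the reaction temperature (hydrogen shift from the phenol along the abnormal Claisen path, or loss of the allyl unit), so that the reverse-prenyl group is not retained. The fallback sets out from 1 and comes back at 7; it replaces the sigmatropic shift by a cross-coupling. Selective O-4 methylation of 1 (Li2CO3, MeI, DMF) would give 2,3-dihydroxy-4-methoxybenzaldehyde F8. Ketalisation with 4 (K2CO3, MeCN) would give 7-methoxy-2,2-diphenyl-1,3-benzodioxole-4-carbaldehyde F9. NBS should brominate the position ortho to methoxy and meta to the formyl group to give 6-bromo-7-methoxy-2,2-diphenyl-1,3-benzodioxole-4-carbaldehyde F10. A gamma-selective Suzuki–Miyaura coupling of F10 with prenylboronic acid pinacol ester (Pd(OAc)2 with a dialkylbiarylphosphine chosen for the branched isomer, aqueous K3PO4, THF, 40 °C) would then deliver 7 directly.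

**Further compounds**

F1 | step 12 | 1-[4-(tert-butyldimethylsilyloxy)-2-hydroxyphenyl]-2-[7-methoxy-6-(2-methylbut-3-en-2-yl)-2,2-diphenyl-1,3-benzodioxol-4-yl]ethan-1-one | Oc1cc(O[Si](C)(C)C(C)(C)C)ccc1C(=O)Cc1cc(C(C)(C)C=C)c(OC)c2OC(c3ccccc3)(c3ccccc3)Oc12
F2 | step 12 | 7-(tert-butyldimethylsilyloxy)-3-[7-methoxy-6-(2-methylbut-3-en-2-yl)-2,2-diphenyl-1,3-benzodioxol-4-yl]-4H-chromen-4-one | C=CC(C)(C)c1cc(C2=COc3cc(O[Si](C)(C)C(C)(C)C)ccc3C2=O)c2OC(c3ccccc3)(c3ccccc3)Oc2c1OC
F3 | step 12 | (3S,4S)-7-(tert-butyldimethylsilyloxy)-3-[7-methoxy-6-(2-methylbut-3-en-2-yl)-2,2-diphenyl-1,3-benzodioxol-4-yl]chroman-4-ol (cis) | C=CC(C)(C)c1cc([C@H]2COc3cc(O[Si](C)(C)C(C)(C)C)ccc3[C@H]2O)c2OC(c3ccccc3)(c3ccccc3)Oc2c1OC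
F4 | step 14 | 1-[4-(tert-butyldimethylsilyloxy)-2-methoxyphenyl]-2-[2,3-dihydroxy-4-methoxy-5-(2-methylbut-3-en-2-yl)phenyl]ethan-1-one | COc1cc(O[Si](C)(C)C(C)(C)C)ccc1C(=O)Cc1cc(C(C)(C)C=C)c(OC)c(O)c1O
F5 | step 14 | 1-[4-(tert-butyldimethylsilyloxy)-2-methoxyphenyl]-2-[2,3-bis(tert-butyldimethylsilyloxy)-4-methoxy-5-(2-methylbut-3-en-2-yl)phenyl]ethan-1-one | COc1cc(O[Si](C)(C)C(C)(C)C)ccc1C(=O)Cc1cc(C(C)(C)C=C)c(OC)c(O[Si](C)(C)C(C)(C)C)c1O[Si](C)(C)C(C)(C)C
F6 | step 14 | 2-diazo-1-[4-(tert-butyldimethylsilyloxy)-2-methoxyphenyl]-2-[2,3-bis(tert-butyldimethylsilyloxy)-4-methoxy-5-(2-methylbut-3-en-2-yl)phenyl]ethan-1-one | COc1cc(O[Si](C)(C)C(C)(C)C)ccc1C(=O)C(=[N+]=[N-])c1cc(C(C)(C)C=C)c(OC)c(O[Si](C)(C)C(C)(C)C)c1O[Si](C)(C)C(C)(C)C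
F7 | step 14 | (3S)-7-(tert-butyldimethylsilyloxy)-3-[2,3-bis(tert-butyldimethylsilyloxy)-4-methoxy-5-(2-methylbut-3-en-2-yl)phenyl]chroman-4-one | C=CC(C)(C)c1cc([C@H]2COc3cc(O[Si](C)(C)C(C)(C)C)ccc3C2=O)c(O[Si](C)(C)C(C)(C)C)c(O[Si](C)(C)C(C)(C)C)c1OC
F8 | step 3 | 2,3-dihydroxy-4-methoxybenzaldehyde | COc1ccc(C=O)c(O)c1O
F9 | step 3 | 7-methoxy-2,2-diphenyl-1,3-benzodioxole-4-carbaldehyde | COc1ccc(C=O)c2OC(c3ccccc3)(c3ccccc3)Oc12
F10 | step 3 | 6-bromo-7-methoxy-2,2-diphenyl-1,3-benzodioxole-4-carbaldehyde | COc1c(Br)cc(C=O)c2OC(c3ccccc3)(c3ccccc3)Oc12
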